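In the ash flask, after the feed, substrate fell at 3.34 min⁻¹ and ring at 0.320 min⁻¹, so substrate went about ten times as fast. Here is what you take over.

| setting | oak | ash | ochre | grey | teal | blue | green |
|---|---|---|---|---|---|---|---|
| substrate | 20 mM | 20 mM | 20 mM | 20 mM | 20 mM | 20 mM | 20 mM |
| activator | 0.63 equiv (fed, over 50 s) | 13 equiv (fed, over 50 s) | 1.00 equiv (fed, over 50 s) | 2.00 equiv (fed, over 50 s) | 4.00 equiv (fed, over 50 s) | 8.00 equiv (fed, over 50 s) | 15.0 equiv (fed, over 50 s) |
| remark | run made earlier; the fed solution adds 1.0 times the starting volume | run made earlier; the fed solution adds 1.0 times the starting volume | the fed solution adds 1.0 times the starting volume | the fed solution adds 1.0 times the starting volume | the fed solution adds 1.0 times the starting volume | the fed solution adds 1.0 times the starting volume | the fed solution adds 1.0 times the starting volume |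
| time |  |  | 3.0 min | 3.0 min | 3.0 min | 3.0 min | 3.0 min |

| run | time / min | ring / % | substrate / % |
|---|---|---|---|
| oak | 0.250 | 0 | 98.6 |
| oak | 0.833 | 4.3 | 93.3 |
| oak | 1.33 | 9.1 | 86.3 |
| oak | 2.00 | 13.4 | 80.0 |
| oak | 3.00 | 20.4 | 72.4 |
| ash | 0.250 | 6.0 | 82.7 |
| ash | 0.833 | 47.4 | 22.1 |
| ash | 1.33 | 61.5 | 4.2 |
| ash | 2.00 | 56.2 | 1.5 |
| ash | 3.00 | 40.8 | 0.6 |

(readings scatter by 0.5 percentage points)

- percent here means substrate units held: one open dimer counts as two
- amounts are per litre of the starting volume; all of the dose is in the solution fed
- steps thought possible: substrate + activator -> activated form; activated form -> ring; substrate + activated form -> open dimer; activator + ring -> over-reaction product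
- "hardly changes" means that all values lie within two and a half points (for a concentration: within two and a half percent of the largest)

1. amount of ring at the end, in percent of the substrate charged for ochre, grey, teal, blue, green, in this order
2. the shape of the row from first to last (rises, then falls / hardly changes / falls, then rises / falls all the way / rises all the way)

1. Activator attacks both substrate and ring, and both meet the same activator, so the dose largely cancels from the ratio of their rates. Call this the selectivity factor, substrate rate over ring rate: 10.4, a reading from ash with its scatter.

2. Until late in a run, over-reaction is a small correction to the ring made. For two steps in a row with that ratio, ring peaks when the substrate left is the factor raised to the power minus S/(S-1), here 7.48% of the charge. That is your estimated stopping point.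

3. This reckoning lets substrate become ring at once, so in it the dose cancels from that point and moves how soon you get there. That is rough: ash's highest ring reading, 61.5%, came with 4.2% of the substrate left, less than that point. Scaling ash's substrate rate to the dose and counting from mid-feed, which leaves 2.58 min, the point falls at 3.0 min for about 3.91 equiv. My reckoning therefore puts teal, charged 4.00 equiv, highest, so the row should rise, then fall.

4. The forecast gave 29.5%, 46%, 58%, 53% and 35%, rises, then falls: “The ring therefore peaks near 4 equiv.”

The flasks gave 29.8%, 48.1%, 62.5%, 56.9% and 35.5%, rises, then falls.

    substrate + activator → activated form (k = 0.370 M⁻¹ s⁻¹)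
    activated form → ring (k = 0.0870 s⁻¹)
    substrate + activated form → open dimer (k = 1.40 M⁻¹ s⁻¹)
    activator + ring → over-reaction product (k = 0.0500 M⁻¹ s⁻¹)

In ochre at 3.00 min, activator went to activation 15 times as fast as to over-reaction, with 59.7% of the substrate left and 29.8% as ring. Against the estimated stopping point of 7.48%, teal held 11.8% of its substrate and blue 1.25%, the two sides of the estimate, and the row turns between them at 4.9 equiv.

The data are simulated from invented constants; scatter was added.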